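The amounts were 1.10 incoming ligand for each starting complex in both flasks, and the two flasks differed in their scavenger.

| setting | Sunday's | Monday's |
|---|---|---|
| starting complex | 0.20 M | 0.20 M |
| incoming ligand | 0.220 M | 0.220 M |
| scavenger | 0.240 M | 0.160 M |
| time | 15 min | 15 min |

    starting complex + incoming ligand → leaving ligand + complex with one exchanged (k1 = 0.24 /M/min)
    complex with one exchanged + incoming ligand → leaving ligand + complex with two exchanged (k2 = 0.50 /M/min)
    leaving ligand + incoming ligand ⇌ idle adduct, settled at all times (K3 = 120 /M)
    scavenger + leaving ligand → scavenged by-product (k4 = 3.1 /M/min)
    2 incoming ligand → homo dimer (k5 = 0.12 /M/min)

- what is said of leaving ligand includes idle adduct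
- where a step has two of a species, its rate is k times that concentration squared, and two are used at each turn
- run time (Sunday's): 15 min

1. part of the starting complex that has reacted at the end, Sunday's
2. part of the starting complex that has reacted at the end, Monday's
3. what raising the concentration of scavenger from its lowest to its highest value here does to the part of the starting complex that has reacted (changes below 5 percentage points count as none) (no change / it rises / it falls)

I wrote this reckoning at the start, for whoever took over the bench. At the charged ligand, one freed leaving ligand in 27.4 stayed free, the others sitting as idle adduct. At that charged ligand the scavenger needed 25.5 min to halve that pool in Sunday's flask and 38.3 min in Monday's, longer than the run, but these times hold at the charge only and shorten as the ligand falls. As a rough step I left the scavenger out of my reckoning, and I priced each reacted starting complex at two incoming ligand: one entering it, one tied up in the adduct.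

With the starting complex held at its charge, that price took 76.3% of the ligand during the run. The homo dimer pulled beside it, at 0.550 of that pull at the charge. The first exchange has twice the dimer's constant, and so the sum came out simple. The fraction left came to 70.4%: one divided by one plus that pull times that share. That gave 29.6% reacted for both flasks, and with the scavenger left out I expected no change.

The forecast gave 33% for Sunday's, 31% for Monday's and no change, holding that the leaving ligand “locks much of what remains in the idle adduct”.

Sunday's flask reached 31.0% and Monday's 30.5%, which is no change, with 0.46 percentage points between them. Sunday's flask ended with 24% of its incoming ligand, the limiting reagent, against 69% of its starting complex. For the neighbouring flask, Sunday's with 0.55 M of incoming ligand, I scaled the pull with the charge, and the fraction left came to 48.8%. That flask ended with 48% of its starting complex.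

The constants are those of an exercise.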